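## Retrosynthetic overview

1. Feature used: ring A (C4a, C5, C6, C7, C8, C8a) is a hexasubstituted benzene with oxygen on C5, C7 and C8a and carbon on C4a, C6 and C8. It is not taken from a phloroglucinol but built last, from open-chain carbon, onto the finished ring C by a Diels–Alder reaction and aromatization.
2. Key disconnection C4a–C5 and C8–C8a: the C5–C6–C7–C8 unit is a 1-methoxy-1,3-bis(silyloxy)diene that already carries both prenyl groups. The C4a=C8a unit is the C5=C6 bond of a 2-aryl-3-alkoxy-4-pyranone (O1, C2, C3, C4 and ring B in place), activated by a 5-phenylsulfinyl group that then leaves by syn-elimination.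
3. Diene: methyl acetoacetate, γ-prenylation of the dianion, α-prenylation of the resulting β-keto ester, then double O-silylation; both C–prenyl bonds are enolate alkylations, so no aromatic C-prenylation is needed.
4. Dienophile: 2-hydroxy-1-(4-hydroxyphenyl)ethanone, MOM protection, C-acylation with (phenylsulfanyl)acetyl chloride, one-carbon condensation that closes ring C (O1–C8a bond), S-oxidation.
5. Ring order: B (bought), C (step 3), A (step 8); step 9 removes the two MOM groups.

Key step: step 8

Assumption: the ketene acetal geometry of the diene, the sulfur configuration of the sulfoxide and the relative configuration of the cycloadduct (apart from its cis ring fusion) are left as mixtures, because every stereocenter made on the way is destroyed when ring A aromatizes, and the target has none.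

## Route

Step 1
Reactants: 1 2-hydroxy-1-(4-hydroxyphenyl)ethan-1-one
Product: 2 2-(methoxymethoxy)-1-[4-(methoxymethoxy)phenyl]ethan-1-one
Conditions: MOMCl (2.6 equiv), i-Pr2NEt (3.2 equiv), CH2Cl2, 0 °C → rt
Reagents that add atoms: chloromethyl methyl ether (MOMCl, two equivalents incorporated), COCCl
Why: Acetal-forming O-alkylation (MOM protection) of the phenol and the primary ketol hydroxyl under amine base masks the two oxygens that become 4'-OH and 3-OH and leaves the CH2 as the only enolizable position.

Step 2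
Reactants: 2 2-(methoxymethoxy)-1-[4-(methoxymethoxy)phenyl]ethan-1-one; 3 (phenylsulfanyl)acetyl chloride
Product: 4 2-(methoxymethoxy)-1-[4-(methoxymethoxy)phenyl]-4-(phenylsulfanyl)butane-1,3-dione (racemic, largely enolized)
Conditions: LiN(SiMe3)2 (2.2 equiv), THF, −78 °C; then 3 (1.1 equiv), −78 → 0 °C; aq. NH4Cl
Reagents that add atoms: none
Why: Crossed Claisen-type C-acylation of the chelated lithium enolate of the α-alkoxy ketone should give the 1,3-diketone, and the second equivalent of base converts it into its enolate, which protects it from a second acylation.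

Step 3
Reactants: 4 2-(methoxymethoxy)-1-[4-(methoxymethoxy)phenyl]-4-(phenylsulfanyl)butane-1,3-dione; 5 tert-butoxybis(dimethylamino)methane
Product: 7 3-(methoxymethoxy)-2-[4-(methoxymethoxy)phenyl]-5-(phenylsulfanyl)-4H-pyran-4-one, via enaminone 6 (not isolated)
Conditions: 5 (1.3 equiv), PhMe, 70 °C; then AcOH (5 equiv), 60 °C
Reagents that add atoms: none
Why: Aminomethylenation of the only CH2 (activated by C=O and S) followed by cyclization of the aryl-ketone enol oxygen onto the aminomethylene carbon with loss of Me2NH (4-pyranone synthesis from a 1,3-diketone, 6-endo addition–elimination) should close ring C; the non-methylating aminal ester avoids O-methylation of the enol.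

Step 4
Reactants: 7 3-(methoxymethoxy)-2-[4-(methoxymethoxy)phenyl]-5-(phenylsulfanyl)-4H-pyran-4-one
Product: 8 3-(methoxymethoxy)-2-[4-(methoxymethoxy)phenyl]-5-(phenylsulfinyl)-4H-pyran-4-one (racemic at sulfur)
Conditions: mCPBA (1.0 equiv), CH2Cl2, −78 → −30 °C
Reagents that add atoms: 3-chloroperoxybenzoic acid (mCPBA), O=C(OO)c1cccc(Cl)c1
Why: Chemoselective sulfide-to-sulfoxide oxidation with one equivalent of peracid at low temperature, where sulfur reacts far faster than the electron-poor pyranone double bonds; the sulfur configuration is irrelevant.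

Step 5
Reactants: 9 methyl 3-oxobutanoate (methyl acetoacetate); 10 1-bromo-3-methylbut-2-ene (prenyl bromide)
Product: 11 methyl 7-methyl-3-oxooct-6-enoate
Conditions: NaH (1.1 equiv), THF, 0 °C; n-BuLi (1.05 equiv), 0 °C; 10 (1.0 equiv), 0 °C → rt; 1 M aq. HCl
Reagents that add atoms: none
Why: Acetoacetate dianion alkylation, in which the sodium lithium dianion reacts with one equivalent of the allylic bromide only at the more basic γ-carbon and the remaining stabilized enolate is protonated on work-up.

Step 6
Reactants: 11 methyl 7-methyl-3-oxooct-6-enoate; 10 1-bromo-3-methylbut-2-ene (prenyl bromide)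
Product: 12 methyl 7-methyl-2-(3-methylbut-2-en-1-yl)-3-oxooct-6-enoate (racemic)
Conditions: NaH (1.0 equiv), THF, 0 °C; 10 (1.0 equiv), 0 °C → rt; aq. NH4Cl
Reagents that add atoms: none
Why: Acetoacetic ester alkylation, in which the sodium enolate of the β-keto ester is C-alkylated at the α-carbon by the allylic bromide (SN2) and one equivalent each of base and bromide limits double alkylation; the α-stereocenter is racemic and is removed in step 7.

Step 7
Reactants: 12 methyl 7-methyl-2-(3-methylbut-2-en-1-yl)-3-oxooct-6-enoate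
Product: 14 (3Z)-1-methoxy-7-methyl-2-(3-methylbut-2-en-1-yl)-1,3-bis(trimethylsilyloxy)octa-1,3,6-triene, via silyl enol ether 13 (not isolated)
Conditions: NaN(SiMe3)2 (1.05 equiv), THF, −78 °C, Me3SiCl (1.1 equiv), → 0 °C; then LiN(i-Pr)2 (1.15 equiv), −78 °C, Me3SiCl (1.2 equiv); pentane, filtration under Ar, used crude
Reagents that add atoms: chlorotrimethylsilane (two equivalents incorporated), C[Si](C)(C)Cl
Why: Two-stage silyl ketene acetal formation: O-silylation of the β-keto ester enolate, then kinetic γ-deprotonation of the resulting vinylogous ester and O-silylation, should give the 1-methoxy-1,3-bis(silyloxy)diene, with the 3Z geometry following from the extended dienolate.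

Step 8
Reactants: 8 3-(methoxymethoxy)-2-[4-(methoxymethoxy)phenyl]-5-(phenylsulfinyl)-4H-pyran-4-one; 14 (3Z)-1-methoxy-7-methyl-2-(3-methylbut-2-en-1-yl)-1,3-bis(trimethylsilyloxy)octa-1,3,6-triene (2 equiv)
Product: 18 5,7-dihydroxy-3-(methoxymethoxy)-2-[4-(methoxymethoxy)phenyl]-6,8-bis(3-methylbut-2-en-1-yl)-4H-chromen-4-one, via cis-fused cycloadduct 15 (not isolated), via 5,8-dihydrochromenone 16 (not isolated), via bis(trimethylsilyl) ether 17 (not isolated)
Conditions: PhMe, 80 °C, then 110 °C (sealed tube, Ar); then 1 M aq. HCl, THF, 0 °C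
Reagents that add atoms: none
Why: Proposed new method: the electron-rich diene 14 (largest HOMO coefficient at C4) should add across the C5=C6 bond of 8, the only pyranone double bond whose LUMO is lowered by both the C4 carbonyl and the sulfinyl group, in a polar, asynchronous [4+2] cycloaddition that joins diene C4 to pyranone C6 (future C8–C8a) and the ketene acetal carbon to pyranone C5 (future C4a–C5), so that ring A is closed as a six-membered carbocycle by intermolecular cycloaddition. The closest known reaction type is the annulation of 1-alkoxy-1,3-bis(silyloxy)dienes with halo- and sulfinylquinones and the Diels–Alder reaction of acceptor-substituted chromones and 4-pyranone-3-carboxylates with 2-silyloxydienes, each followed by elimination to the arene. Suprafacial addition places the sulfinyl group and H-8a cis in 15, which is what the thermal syn-elimination of benzenesulfenic acid needs; it has no other β-hydrogen, so C4a=C8a is restored without base and therefore without a carbanion that could expel the ring oxygen O1. Vinylogous loss of methanol from the ketal carbon C5 and H-8 then aromatizes ring A, and dilute acid removes the two silyl groups. No stereocenter survives, so endo/exo and sulfur configuration do not matter. The step needs regioselectivity (oxygen on C5 and C7, prenyl on C6 and C8), which the polarity match secures: C6 of 8 is the β-carbon of the activated enone, while the C2=C3 bond is tetrasubstituted, donor-substituted and not activated by sulfur.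

Step 9
Reactants: 18 5,7-dihydroxy-3-(methoxymethoxy)-2-[4-(methoxymethoxy)phenyl]-6,8-bis(3-methylbut-2-en-1-yl)-4H-chromen-4-one
Product: 19 6,8-diprenylkaempferol, 3,5,7-trihydroxy-2-(4-hydroxyphenyl)-6,8-bis(3-methylbut-2-en-1-yl)-4H-chromen-4-one
Conditions: 2 M aq. HCl, MeOH, 45 °C
Reagents that add atoms: none
Why: Acid-catalysed acetal cleavage (MOM removal) in methanol, which takes up the oxocarbenium ion as dimethoxymethane; dilute acid at moderate temperature is chosen because prenyl groups next to free phenols can cyclize to chromans under stronger acid.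

## Compound list

1 | 2-hydroxy-1-(4-hydroxyphenyl)ethan-1-one | O=C(CO)c1ccc(O)cc1 | starting material
2 | 2-(methoxymethoxy)-1-[4-(methoxymethoxy)phenyl]ethan-1-one | COCOCC(=O)c1ccc(OCOC)cc1 | intermediate
3 | (phenylsulfanyl)acetyl chloride | O=C(Cl)CSc1ccccc1 | starting material
4 | 2-(methoxymethoxy)-1-[4-(methoxymethoxy)phenyl]-4-(phenylsulfanyl)butane-1,3-dione (racemic, drawn as the diketone) | COCOC(C(=O)CSc1ccccc1)C(=O)c1ccc(OCOC)cc1 | intermediate
5 | tert-butoxybis(dimethylamino)methane | CC(C)(C)OC(N(C)C)N(C)C | starting material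
6 | 5-(dimethylamino)-2-(methoxymethoxy)-1-[4-(methoxymethoxy)phenyl]-4-(phenylsulfanyl)pent-4-ene-1,3-dione (formed in the flask, alkene geometry not defined) | COCOC(C(=O)C(Sc1ccccc1)=CN(C)C)C(=O)c1ccc(OCOC)cc1 | intermediate
7 | 3-(methoxymethoxy)-2-[4-(methoxymethoxy)phenyl]-5-(phenylsulfanyl)-4H-pyran-4-one | COCOc1ccc(cc1)-c1occ(Sc2ccccc2)c(=O)c1OCOC | intermediate
8 | 3-(methoxymethoxy)-2-[4-(methoxymethoxy)phenyl]-5-(phenylsulfinyl)-4H-pyran-4-one (racemic at sulfur) | COCOc1ccc(cc1)-c1occ(S(=O)c2ccccc2)c(=O)c1OCOC | intermediate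
9 | methyl 3-oxobutanoate (methyl acetoacetate) | COC(=O)CC(C)=O | starting material
10 | 1-bromo-3-methylbut-2-ene (prenyl bromide) | CC(C)=CCBr | starting material
11 | methyl 7-methyl-3-oxooct-6-enoate | COC(=O)CC(=O)CCC=C(C)C | intermediate
12 | methyl 7-methyl-2-(3-methylbut-2-en-1-yl)-3-oxooct-6-enoate (racemic) | COC(=O)C(CC=C(C)C)C(=O)CCC=C(C)C | intermediate
13 | methyl 7-methyl-2-(3-methylbut-2-en-1-yl)-3-(trimethylsilyloxy)octa-2,6-dienoate (formed in the flask, enol ether geometry not defined) | COC(=O)C(CC=C(C)C)=C(O[Si](C)(C)C)CCC=C(C)C | intermediate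
14 | (3Z)-1-methoxy-7-methyl-2-(3-methylbut-2-en-1-yl)-1,3-bis(trimethylsilyloxy)octa-1,3,6-triene (C1=C2 geometry mixed) | CC(C)=CC/C=C(\O[Si](C)(C)C)C(CC=C(C)C)=C(OC)O[Si](C)(C)C | intermediate
15 | cis-5-methoxy-3-(methoxymethoxy)-2-[4-(methoxymethoxy)phenyl]-6,8-bis(3-methylbut-2-en-1-yl)-4a-(phenylsulfinyl)-5,7-bis(trimethylsilyloxy)-4a,5,8,8a-tetrahydro-4H-chromen-4-one (formed in the flask; racemic, cis ring fusion, mixed at C5, C8 and S) | COCOc1ccc(cc1)C1=C(OCOC)C(=O)[C@@]2(S(=O)c3ccccc3)[C@@H](O1)C(CC=C(C)C)C(O[Si](C)(C)C)=C(CC=C(C)C)C2(OC)O[Si](C)(C)C | intermediate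
16 | 5-methoxy-3-(methoxymethoxy)-2-[4-(methoxymethoxy)phenyl]-6,8-bis(3-methylbut-2-en-1-yl)-5,7-bis(trimethylsilyloxy)-5,8-dihydro-4H-chromen-4-one (formed in the flask; diastereomer mixture) | COCOc1ccc(cc1)C1=C(OCOC)C(=O)C2=C(O1)C(CC=C(C)C)C(O[Si](C)(C)C)=C(CC=C(C)C)C2(OC)O[Si](C)(C)C | intermediate
17 | 3-(methoxymethoxy)-2-[4-(methoxymethoxy)phenyl]-6,8-bis(3-methylbut-2-en-1-yl)-5,7-bis(trimethylsilyloxy)-4H-chromen-4-one (formed in the flask) | COCOc1ccc(cc1)-c1oc2c(CC=C(C)C)c(O[Si](C)(C)C)c(CC=C(C)C)c(O[Si](C)(C)C)c2c(=O)c1OCOC | intermediate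
18 | 5,7-dihydroxy-3-(methoxymethoxy)-2-[4-(methoxymethoxy)phenyl]-6,8-bis(3-methylbut-2-en-1-yl)-4H-chromen-4-one | COCOc1ccc(cc1)-c1oc2c(CC=C(C)C)c(O)c(CC=C(C)C)c(O)c2c(=O)c1OCOC | intermediate
19 | 6,8-diprenylkaempferol, 3,5,7-trihydroxy-2-(4-hydroxyphenyl)-6,8-bis(3-methylbut-2-en-1-yl)-4H-chromen-4-one | CC(C)=CCc1c(O)c(CC=C(C)C)c2oc(-c3ccc(O)cc3)c(O)c(=O)c2c1O | target

## Summary

Total step count: 9.
Longest linear sequence: 6 steps (steps 1, 2, 3, 4, 8, 9); the diene branch (steps 5, 6 and 7) joins at step 8.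

## Steps most likely to fail

**Step 8 (the proposed step).** The vinylogous-ester double bond of 8 may be too poor a dienophile, so that the slow cycloaddition loses to protodesilylation of the diene, to silyl transfer from the diene to the sulfoxide oxygen or to thermal decomposition of the sulfoxide. The first C–C bond may also form without ring closure. The fallback uses known chemistry and buys ring A instead of building it; it sets out from 10 and comes back at 19. Commercial 1-(2,4,6-trihydroxyphenyl)ethanone is C-prenylated twice with 10 in aqueous KOH to give 1-[2,4,6-trihydroxy-3,5-bis(3-methylbut-2-en-1-yl)phenyl]ethanone F1. The 4-hydroxyl and one ortho hydroxyl are protected with MOMCl and i-Pr2NEt to give 1-[2-hydroxy-4,6-bis(methoxymethoxy)-3,5-bis(3-methylbut-2-en-1-yl)phenyl]ethanone F2. Claisen–Schmidt condensation with commercial 4-(methoxymethoxy)benzaldehyde (KOH, EtOH) should give the (E)-chalcone F3. Algar–Flynn–Oyamada oxidation (H2O2, NaOH, MeOH), in which aurone formation is the known competitor, should give 3-hydroxy-5,7-bis(methoxymethoxy)-2-[4-(methoxymethoxy)phenyl]-6,8-bis(3-methylbut-2-en-1-yl)-4H-chromen-4-one F4. Acid as in step 9 then gives 19.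

**Step 2.** O-acylation of the enolate, ketene formation from the enolizable acid chloride and double acylation may outrun C-acylation at the oxygen-bearing carbon. The fallback makes the C–C bond at the aldehyde oxidation level and oxidizes afterwards; it sets out from 2 and comes back at 4. The lithium enolate of 2 (LiN(SiMe3)2, THF, −78 °C) is added to freshly distilled (phenylsulfanyl)acetaldehyde in an aldol addition to give 3-hydroxy-2-(methoxymethoxy)-1-[4-(methoxymethoxy)phenyl]-4-(phenylsulfanyl)butan-1-one F5 as a diastereomer mixture. Oxidation of the secondary alcohol with Dess–Martin periodinane gives 4.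

**Step 9.** Under the acid needed for acetal cleavage, a prenyl group may cyclize onto a neighbouring free phenol (chroman formation) or add methanol. The fallback moves the acid step in front of the prenyl-bearing stage and ends with silyl groups only; it sets out from 8 and comes back at 19. The MOM groups of 8 are removed with HCl in MeOH to give 3-hydroxy-2-(4-hydroxyphenyl)-5-(phenylsulfinyl)-4H-pyran-4-one F6. Silylation with N,O-bis(trimethylsilyl)acetamide gives 5-(phenylsulfinyl)-3-(trimethylsilyloxy)-2-[4-(trimethylsilyloxy)phenyl]-4H-pyran-4-one F7 in the flask, which is heated with 14 as in step 8. The cis-fused cycloadduct F8 should lose benzenesulfenic acid to give the 5,8-dihydrochromenone F9, and then methanol to give the tetrakis(trimethylsilyl) ether of the target F10. Citric acid in methanol then gives 19 without strong acid.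

## Further compounds

F1 | step 8 | 1-[2,4,6-trihydroxy-3,5-bis(3-methylbut-2-en-1-yl)phenyl]ethanone | CC(=O)c1c(O)c(CC=C(C)C)c(O)c(CC=C(C)C)c1O
F2 | step 8 | 1-[2-hydroxy-4,6-bis(methoxymethoxy)-3,5-bis(3-methylbut-2-en-1-yl)phenyl]ethanone | CC(=O)c1c(O)c(CC=C(C)C)c(OCOC)c(CC=C(C)C)c1OCOC
F3 | step 8 | (E)-1-[2-hydroxy-4,6-bis(methoxymethoxy)-3,5-bis(3-methylbut-2-en-1-yl)phenyl]-3-[4-(methoxymethoxy)phenyl]prop-2-en-1-one | COCOc1ccc(/C=C/C(=O)c2c(O)c(CC=C(C)C)c(OCOC)c(CC=C(C)C)c2OCOC)cc1
F4 | step 8 | 3-hydroxy-5,7-bis(methoxymethoxy)-2-[4-(methoxymethoxy)phenyl]-6,8-bis(3-methylbut-2-en-1-yl)-4H-chromen-4-one | COCOc1ccc(cc1)-c1oc2c(CC=C(C)C)c(OCOC)c(CC=C(C)C)c(OCOC)c2c(=O)c1O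
F5 | step 2 | 3-hydroxy-2-(methoxymethoxy)-1-[4-(methoxymethoxy)phenyl]-4-(phenylsulfanyl)butan-1-one (diastereomer mixture) | COCOC(C(O)CSc1ccccc1)C(=O)c1ccc(OCOC)cc1
F6 | step 9 | 3-hydroxy-2-(4-hydroxyphenyl)-5-(phenylsulfinyl)-4H-pyran-4-one (racemic at sulfur) | O=c1c(S(=O)c2ccccc2)coc(-c2ccc(O)cc2)c1O
F7 | step 9 | 5-(phenylsulfinyl)-3-(trimethylsilyloxy)-2-[4-(trimethylsilyloxy)phenyl]-4H-pyran-4-one | C[Si](C)(C)Oc1ccc(cc1)-c1occ(S(=O)c2ccccc2)c(=O)c1O[Si](C)(C)C
F8 | step 9 | cis-5-methoxy-6,8-bis(3-methylbut-2-en-1-yl)-4a-(phenylsulfinyl)-3,5,7-tris(trimethylsilyloxy)-2-[4-(trimethylsilyloxy)phenyl]-4a,5,8,8a-tetrahydro-4H-chromen-4-one (racemic, mixed at C5, C8 and S) | C[Si](C)(C)Oc1ccc(cc1)C1=C(O[Si](C)(C)C)C(=O)[C@@]2(S(=O)c3ccccc3)[C@@H](O1)C(CC=C(C)C)C(O[Si](C)(C)C)=C(CC=C(C)C)C2(OC)O[Si](C)(C)C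
F9 | step 9 | 5-methoxy-6,8-bis(3-methylbut-2-en-1-yl)-3,5,7-tris(trimethylsilyloxy)-2-[4-(trimethylsilyloxy)phenyl]-5,8-dihydro-4H-chromen-4-one (diastereomer mixture) | C[Si](C)(C)Oc1ccc(cc1)C1=C(O[Si](C)(C)C)C(=O)C2=C(O1)C(CC=C(C)C)C(O[Si](C)(C)C)=C(CC=C(C)C)C2(OC)O[Si](C)(C)C
F10 | step 9 | 6,8-bis(3-methylbut-2-en-1-yl)-3,5,7-tris(trimethylsilyloxy)-2-[4-(trimethylsilyloxy)phenyl]-4H-chromen-4-one | C[Si](C)(C)Oc1ccc(cc1)-c1oc2c(CC=C(C)C)c(O[Si](C)(C)C)c(CC=C(C)C)c(O[Si](C)(C)C)c2c(=O)c1O[Si](C)(C)C
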